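**Retrosynthetic overview**

- The diarylmethane C–C bond is cut last. Both halves come from one (S)-configured phenol monomer, one portion of which is used as its p-quinone methide equivalent (biomimetic Friedel–Crafts benzylation); only O-demethylation follows.
- The monomer's cyclopentane (locants: C1 = aryl- and methyl-bearing quaternary carbon, C2 = CMe2, C3–C5 = CH2) goes back, through Wolff–Kishner and dealkoxycarbonylation retrons, to a β-keto ester.
- That β-keto ester is made by a formal (3+2) radical–polar crossover annulation that forms C2–C3 and C4–C5 in one operation: a 3-isopropenyl-3-methylbenzofuran-2(3H)-one supplies C5–C1–C2 and methyl acrylate supplies C3–C4.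
- Enabling feature: the phenol oxygen on the arene carbon ortho to the one that carries C1 ties C1 and the future C5 into a temporary five-membered aryl-ester lactone (activated acyl acceptor, no α-hydrogen), and the CMe2 carbon next to C1 is a tertiary radical site unmasked from an isopropenyl group.
- The quaternary stereocenter is set before the annulation by catalytic enantioselective O→C acetyl transfer; ring order: temporary lactone, then cyclopentane (the lactone opens in the same step).

Key step: step 6

Assumption: the chiral acyl-transfer catalyst is accessible in both antipodes and the antipode that delivers the (R)-configured keto lactone is used; the sense of induction is to be assigned on the first run.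

**Step 1**
Reactants: 1 2-methoxy-4-methylphenol (creosol); 2 ethyl pyruvate
Product: 4 (±)-3-hydroxy-7-methoxy-3,5-dimethyl-1-benzofuran-2(3H)-one, via open hydroxy ester 3 (not isolated)
Conditions: TiCl4 (1.1 equiv), CH2Cl2, −30 °C → rt; then cat. p-TsOH, PhMe, 80 °C
Reagents that add atoms: none
Why: Friedel–Crafts ortho-hydroxyalkylation in which the titanium phenoxide chelates the α-keto ester and delivers it to the only free ortho position (the para position carries the methyl group), after which the hydroxy ester lactonises; the carbinol center forms racemic and is removed in step 2.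

**Step 2**
Reactants: 4
Product: 5 (±)-7-methoxy-3,5-dimethyl-1-benzofuran-2(3H)-one
Conditions: H2 (3 atm), 10% Pd/C, AcOH, cat. HClO4, 50 °C
Reagents that add atoms: none
Why: Acid-assisted catalytic hydrogenolysis of the tertiary benzylic C–O bond, which stands out of the arene plane in the lactone, should give the 3-methyl lactone; its C3 center is racemic and is planarised in step 3.

**Step 3**
Reactants: 5
Product: 6 7-methoxy-3,5-dimethyl-1-benzofuran-2-yl acetate
Conditions: AcCl, Et3N, THF, 0 °C
Reagents that add atoms: acetyl chloride, CC(=O)Cl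
Why: Enol ester formation, in which triethylamine generates the aromatic benzofuran-2-olate that is acylated on oxygen under kinetic control; no stereocenter is present.

**Step 4**
Reactants: 6
Product: 7 (3R)-3-acetyl-7-methoxy-3,5-dimethyl-1-benzofuran-2(3H)-one
Conditions: TADMAP [3-(1-acetoxy-2,2,2-triphenylethyl)-4-(dimethylamino)pyridine, antipode as in the assumption] (5 mol %), CH2Cl2, 0 °C → rt
Reagents that add atoms: none
Why: Black rearrangement (Steglich-type O→C acyl transfer) through an N-acetylpyridinium benzofuran-2-olate ion pair, in which the enolate face left open by the catalyst's triphenylmethyl group is acetylated at C3 and the quaternary stereocenter is set as (R).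

**Step 5**
Reactants: 7
Product: 8 (3S)-7-methoxy-3,5-dimethyl-3-(prop-1-en-2-yl)-1-benzofuran-2(3H)-one
Conditions: Zn, CH2Br2, TiCl4, THF/CH2Cl2, 0 °C → rt
Reagents that add atoms: dibromomethane, BrCBr
Why: Takai–Lombardo methylenation, whose non-basic zinc/titanium methylene reagent should olefinate the ketone chemoselectively beside the lactone without retro-Claisen cleavage; the quaternary center is untouched (the descriptor becomes S only through the change in group priorities).

**Step 6**
Reactants: 8; 9 methyl acrylate
Product: 11 methyl (3S)-3-(2-hydroxy-3-methoxy-5-methylphenyl)-3,4,4-trimethyl-2-oxocyclopentane-1-carboxylate, via ester enolate 10 (not isolated)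
Conditions: Fe(acac)3 (30 mol %), PhSiH2(Oi-Pr) (2.5 equiv), 9 (2 equiv), THF, 40 °C; then 1 M HCl
Reagents that add atoms: none
Why: Proposed new method: an iron hydride formed from Fe(acac)3 and the silane should transfer a hydrogen atom to the terminal CH2 of the isopropenyl group, and the resulting tertiary radical at the future CMe2 carbon should add to methyl acrylate (Giese addition), which forms the CMe2–CH2 bond. The α-ester radical should then be reduced by divalent iron to the trivalent-iron ester enolate 10, which, with no proton source present, attacks the lactone (aryl ester) carbonyl and expels the phenoxide, which forms the second ring bond and turns the lactone carbon into the ring ketone. The closest known reaction types are the iron-mediated reductive coupling of olefins with acrylates and hydrogen-atom-transfer-initiated radical–polar crossover annulations that end in an aldol step; the acyl-transfer terminus is modelled on the Dieckmann condensation and the Baker–Venkataraman acyl shift. The cyclopentane closes by a 5-exo-trig attack of the enolate carbon on the lactone C=O. The only new stereocenter, the ester-bearing ring carbon, is enolisable, uncontrolled and removed in step 7, whereas the quaternary stereocenter has no bond made or broken and no α-hydrogen and is carried through intact. The step needs bimolecular radical addition to outrun 3-exo attack of the radical on the lactone carbonyl (1,2-acyl shift) and 1,2-aryl shift, which the excess of acrylate and the low radical affinity of an ester carbonyl should secure, and it needs acyl transfer to outrun quenching of the enolate, which the aprotic medium, the strained aryl ester and the five-membered transition state should secure.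

**Step 7**
Reactants: 11
Product: 13 (2S)-2-(2-hydroxy-3-methoxy-5-methylphenyl)-2,3,3-trimethylcyclopentan-1-one, via β-keto acid 12 (not isolated)
Conditions: LiCl, H2O (2 equiv), DMSO, 150 °C
Reagents that add atoms: none
Why: Krapcho dealkoxycarbonylation, in which chloride demethylates the ester and the β-keto acid loses CO2, which also erases the uncontrolled ester-bearing stereocenter; the quaternary center has no acidic hydrogen.

**Step 8**
Reactants: 13
Product: 15 2-methoxy-4-methyl-6-[(1S)-1,2,2-trimethylcyclopentyl]phenol, via hydrazone 14 (not isolated)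
Conditions: N2H4·H2O, KOH, diethylene glycol, 130 °C then 200 °C
Reagents that add atoms: none
Why: Wolff–Kishner reduction (Huang–Minlon procedure), in which the hydrazone of the cyclopentanone loses N2 under base to leave the CH2 group while the phenoxide formed in the medium protects the neighbouring methyl ether from nucleophilic cleavage; no stereocenter is touched.

**Step 9**
Reactants: 15
Product: 17 2-methoxy-4-(methoxymethyl)-6-[(1S)-1,2,2-trimethylcyclopentyl]phenol, via quinone methide 16 (not isolated)
Conditions: DDQ (1.05 equiv), MeOH, 0 °C → rt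
Reagents that add atoms: methanol, CO
Why: Quinone dehydrogenation of a 2,6-disubstituted p-cresol, in which DDQ should give the p-quinone methide (an ortho-quinone methide cannot form because the ortho substituent is quaternary) and methanol adds 1,6 to the exocyclic carbon.

**Step 10**
Reactants: 17; 15 (3 equiv, excess recovered)
Product: 19 3-{[4-hydroxy-3-methoxy-5-[(1S)-1,2,2-trimethylcyclopentyl]phenyl]methyl}-2-methoxy-4-methyl-6-[(1S)-1,2,2-trimethylcyclopentyl]phenol, via hydroxybenzyl cation 18 (not isolated)
Conditions: BF3·OEt2 (20 mol %), CH2Cl2, −20 → 0 °C, slow addition of 17 to 15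
Reagents that add atoms: none
Why: Friedel–Crafts benzylation that copies the presumed biosynthesis, in which the Lewis acid ionises the benzyl methyl ether to the para-hydroxy-stabilised benzylic cation 18 (an O-protonated p-quinone methide, the electrophile that exists under acidic conditions) and this is attacked by the ring carbon of 15 that lies ortho to the methoxy group and para to the cyclopentyl group, the only other free ring carbon being shielded by the adjacent quaternary carbon; no stereocenter is formed.

**Step 11**
Reactants: 19
Product: 20 3-{[3,4-dihydroxy-5-[(1S)-1,2,2-trimethylcyclopentyl]phenyl]methyl}-4-methyl-6-[(1S)-1,2,2-trimethylcyclopentyl]benzene-1,2-diol (target)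
Conditions: BBr3 (6 equiv), CH2Cl2, −78 → 0 °C; then H2O
Reagents that add atoms: none
Why: Lewis-acid ether cleavage, in which BBr3 converts both aryl methyl ethers into aryl borates that are hydrolysed to the free catechols; the stereocenters are untouched.

**Compound list**

1 | 2-methoxy-4-methylphenol (creosol) | COc1cc(C)ccc1O | starting material
2 | ethyl pyruvate | CCOC(=O)C(C)=O | starting material
3 | ethyl 2-hydroxy-2-(2-hydroxy-3-methoxy-5-methylphenyl)propanoate (racemic) | CCOC(=O)C(C)(O)c1cc(C)cc(OC)c1O | intermediate
4 | 3-hydroxy-7-methoxy-3,5-dimethyl-1-benzofuran-2(3H)-one (racemic) | COc1cc(C)cc2c1OC(=O)C2(C)O | intermediate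
5 | 7-methoxy-3,5-dimethyl-1-benzofuran-2(3H)-one (racemic) | COc1cc(C)cc2c1OC(=O)C2C | intermediate
6 | 7-methoxy-3,5-dimethyl-1-benzofuran-2-yl acetate | CC(=O)Oc1oc2c(OC)cc(C)cc2c1C | intermediate
7 | (3R)-3-acetyl-7-methoxy-3,5-dimethyl-1-benzofuran-2(3H)-one | COc1cc(C)cc2c1OC(=O)[C@@]2(C)C(C)=O | intermediate
8 | (3S)-7-methoxy-3,5-dimethyl-3-(prop-1-en-2-yl)-1-benzofuran-2(3H)-one | COc1cc(C)cc2c1OC(=O)[C@@]2(C)C(C)=C | intermediate
9 | methyl acrylate | C=CC(=O)OC | starting material
10 | ester enolate of methyl 4-[(3S)-7-methoxy-3,5-dimethyl-2-oxo-2,3-dihydro-1-benzofuran-3-yl]-4-methylpentanoate | COC([O-])=CCC(C)(C)[C@]1(C)C(=O)Oc2c(OC)cc(C)cc21 | intermediate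
11 | methyl (3S)-3-(2-hydroxy-3-methoxy-5-methylphenyl)-3,4,4-trimethyl-2-oxocyclopentane-1-carboxylate (epimers at the ester-bearing carbon) | COC(=O)C1CC(C)(C)[C@@](C)(c2cc(C)cc(OC)c2O)C1=O | intermediate
12 | (3S)-3-(2-hydroxy-3-methoxy-5-methylphenyl)-3,4,4-trimethyl-2-oxocyclopentane-1-carboxylic acid | OC(=O)C1CC(C)(C)[C@@](C)(c2cc(C)cc(OC)c2O)C1=O | intermediate
13 | (2S)-2-(2-hydroxy-3-methoxy-5-methylphenyl)-2,3,3-trimethylcyclopentan-1-one | O=C1CCC(C)(C)[C@@]1(C)c1cc(C)cc(OC)c1O | intermediate
14 | hydrazone of ketone 13 | NN=C1CCC(C)(C)[C@@]1(C)c1cc(C)cc(OC)c1O | intermediate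
15 | 2-methoxy-4-methyl-6-[(1S)-1,2,2-trimethylcyclopentyl]phenol | COc1cc(C)cc([C@@]2(C)CCCC2(C)C)c1O | intermediate
16 | 2-methoxy-4-methylidene-6-[(1S)-1,2,2-trimethylcyclopentyl]cyclohexa-2,5-dien-1-one | COC1=CC(=C)C=C([C@@]2(C)CCCC2(C)C)C1=O | intermediate
17 | 2-methoxy-4-(methoxymethyl)-6-[(1S)-1,2,2-trimethylcyclopentyl]phenol | COCc1cc(OC)c(O)c([C@@]2(C)CCCC2(C)C)c1 | intermediate
18 | {4-hydroxy-3-methoxy-5-[(1S)-1,2,2-trimethylcyclopentyl]phenyl}methylium (4-hydroxybenzyl cation) | COc1cc([CH2+])cc([C@@]2(C)CCCC2(C)C)c1O | intermediate
19 | 3-{[4-hydroxy-3-methoxy-5-[(1S)-1,2,2-trimethylcyclopentyl]phenyl]methyl}-2-methoxy-4-methyl-6-[(1S)-1,2,2-trimethylcyclopentyl]phenol | Cc1cc([C@@]2(C)CCCC2(C)C)c(O)c(OC)c1Cc1cc(OC)c(O)c([C@@]2(C)CCCC2(C)C)c1 | intermediate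
20 | 3-{[3,4-dihydroxy-5-[(1S)-1,2,2-trimethylcyclopentyl]phenyl]methyl}-4-methyl-6-[(1S)-1,2,2-trimethylcyclopentyl]benzene-1,2-diol | Cc1cc([C@@]2(C)CCCC2(C)C)c(O)c(O)c1Cc1cc(O)c(O)c([C@@]2(C)CCCC2(C)C)c1 | target

**Step count and risks**

Total step count: 11. Longest linear sequence: 11 steps (1 to 20; step 10 joins two portions of 15).

Steps most likely to fail:

1. Step 6 (proposed new method). The enolate may be protonated or O-silylated before it transfers the acyl group, the β-keto ester formed may add to excess acrylate, or the tertiary radical may undergo a 1,2-acyl shift before it is trapped. The fallback separates the radical and the ionic event into two known operations. It sets out from 8: the established protic iron-mediated reductive olefin coupling (Fe(acac)3, PhSiH3, EtOH/ethylene glycol, 60 °C, methyl acrylate) should stop at the open-chain adduct methyl 4-[(3S)-7-methoxy-3,5-dimethyl-2-oxo-2,3-dihydro-1-benzofuran-3-yl]-4-methylpentanoate F1. After removal of the acrylate, KOt-Bu in THF at 0 °C should effect the Dieckmann-type acyl transfer, and the route is rejoined at 11.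

2. Step 4. Facial discrimination in the C-acetylation may be poor for the small 3-methyl group, or an uncatalysed racemic acyl transfer may erode the enantiomeric purity. The fallback replaces asymmetric catalysis by resolution. It sets out from 6: rearrangement with achiral 4-(pyrrolidin-1-yl)pyridine should give the racemic keto lactone 3-acetyl-7-methoxy-3,5-dimethyl-1-benzofuran-2(3H)-one F2, whose antipodes are separated by preparative chromatography on a chiral stationary phase; the (R)-antipode rejoins the route at 7.

3. Step 10. The benzylic cation may attack the wrong ring carbon or the phenol oxygen, and 17 may condense with itself or alkylate the product a second time. The fallback fixes the site by directed ortho-metalation instead of electrophilic substitution. It sets out from 15 and comes back at 20. One portion of 15 is O-methylated (MeI, K2CO3, DMF) to 1,2-dimethoxy-5-methyl-3-[(1S)-1,2,2-trimethylcyclopentyl]benzene F3. A second portion is oxidised with excess DDQ in aqueous methanol to 4-hydroxy-3-methoxy-5-[(1S)-1,2,2-trimethylcyclopentyl]benzaldehyde F4 and then O-methylated in the same way to 3,4-dimethoxy-5-[(1S)-1,2,2-trimethylcyclopentyl]benzaldehyde F5. F3 is lithiated with n-BuLi/TMEDA at its only ring position ortho to a methoxy group and added to F5, which should give the diaryl carbinol {2,3-dimethoxy-6-methyl-4-[(1S)-1,2,2-trimethylcyclopentyl]phenyl}{3,4-dimethoxy-5-[(1S)-1,2,2-trimethylcyclopentyl]phenyl}methanol F6. Ionic hydrogenation (Et3SiH, TFA, CH2Cl2) should then give the tetramethyl ether 1,2-dimethoxy-3-{[3,4-dimethoxy-5-[(1S)-1,2,2-trimethylcyclopentyl]phenyl]methyl}-4-methyl-6-[(1S)-1,2,2-trimethylcyclopentyl]benzene F7, and BBr3 in CH2Cl2 should cleave all four methyl ethers to give 20.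

**Further compounds**

F1 | step 6 | methyl 4-[(3S)-7-methoxy-3,5-dimethyl-2-oxo-2,3-dihydro-1-benzofuran-3-yl]-4-methylpentanoate | COC(=O)CCC(C)(C)[C@]1(C)C(=O)Oc2c(OC)cc(C)cc21
F2 | step 4 | 3-acetyl-7-methoxy-3,5-dimethyl-1-benzofuran-2(3H)-one (racemic) | COc1cc(C)cc2c1OC(=O)C2(C)C(C)=O
F3 | step 10 | 1,2-dimethoxy-5-methyl-3-[(1S)-1,2,2-trimethylcyclopentyl]benzene | COc1cc(C)cc([C@@]2(C)CCCC2(C)C)c1OC
F4 | step 10 | 4-hydroxy-3-methoxy-5-[(1S)-1,2,2-trimethylcyclopentyl]benzaldehyde | COc1cc(C=O)cc([C@@]2(C)CCCC2(C)C)c1O
F5 | step 10 | 3,4-dimethoxy-5-[(1S)-1,2,2-trimethylcyclopentyl]benzaldehyde | COc1cc(C=O)cc([C@@]2(C)CCCC2(C)C)c1OC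
F6 | step 10 | {2,3-dimethoxy-6-methyl-4-[(1S)-1,2,2-trimethylcyclopentyl]phenyl}{3,4-dimethoxy-5-[(1S)-1,2,2-trimethylcyclopentyl]phenyl}methanol (carbinol epimers) | Cc1cc([C@@]2(C)CCCC2(C)C)c(OC)c(OC)c1C(O)c1cc(OC)c(OC)c([C@@]2(C)CCCC2(C)C)c1
F7 | step 10 | 1,2-dimethoxy-3-{[3,4-dimethoxy-5-[(1S)-1,2,2-trimethylcyclopentyl]phenyl]methyl}-4-methyl-6-[(1S)-1,2,2-trimethylcyclopentyl]benzene | Cc1cc([C@@]2(C)CCCC2(C)C)c(OC)c(OC)c1Cc1cc(OC)c(OC)c([C@@]2(C)CCCC2(C)C)c1
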